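**Plan**
1. Retrosynthetic cuts, in order: the C6–CH2 bond of the prenyl group (from a C6 iodide); the furan O–C2 bond and the C=C bond of both pyrans (one DDQ oxidation of a 2′-hydroxyisoflavone carrying two chromans); the pyranone bonds C3–C1′ and O1–C2 (oxidative 1,2-aryl shift of a 2′-hydroxychalcone and ring closure); the chalcone Cα=Cβ bond (aldol).
2. Forward: ring-B chroman aldehyde 8 (4 steps) and ring-A iodochroman ketone 16 (5 steps) are joined to chalcone 17; ring C (the pyranone) closes in the key step; the furan and both chromene double bonds follow in one oxidation; the prenyl group comes last.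
3. Enabling feature: the benzofuran benzene ring (C1′–C6′, oxygenated at C2′, C4′ and C5′) is bonded to C3 of the pyranone, next to the C4 carbonyl, and not to C2. This is the isoflavonoid connectivity, and so electron-rich an aryl group shifts readily from Cβ to Cα of an enone.
4. The thallium oxidant attacks any electron-rich alkene, so both pyrans travel as chromans and the prenyl site as an aryl iodide. The ring-B ortho oxygen carries an acid-stable benzyl group so that it cannot close onto the acetal carbon.
5. Stereochemistry: the target has no stereocentre; the E geometry of 17 and the racemic centre of acetal 18 are both erased in the key step.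

Key step: step 11

Remark: 2,4,5-trihydroxybenzaldehyde and 2,4,6-trihydroxyacetophenone are taken as catalogue compounds. Isoflavone numbering (ring A C5–C8, ring C O1–C4, ring B C1′–C6′) is used from 19 onward.
Assumption: mono-benzylation of diol 13 (step 8) goes to the less hindered 7-OH. This is to be confirmed on 14 by an NOE between OCH2Ph and H-8 before the material is carried on.

**Step 1**
Reactants: 1 2,4,5-trihydroxybenzaldehyde; 2 3-methylbut-2-enal
Product: 3 5,8-dihydroxy-2,2-dimethyl-2H-chromene-6-carbaldehyde
Conditions: ethylenediammonium diacetate (10 mol %), xylene, 140 °C, N2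
Reagents that add atoms: 3-methylbut-2-enal, CC(C)=CC=O
Why: Amine-catalysed Knoevenagel-type condensation at C3, the only ring carbon flanked by two hydroxyls, followed by oxa-6π electrocyclisation through the 4-oxygen while the 2-OH stays hydrogen-bonded to the aldehyde, should give the angular chromene as in the chromenylation of 2,4-dihydroxybenzaldehyde.

**Step 2**
Reactants: 3 5,8-dihydroxy-2,2-dimethyl-2H-chromene-6-carbaldehyde
Product: 4 5,8-dihydroxy-2,2-dimethylchromane-6-carbaldehyde
Conditions: H2 (1 atm), Pd/C, EtOAc, rt
Reagents that add atoms: none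
Why: Heterogeneous catalytic hydrogenation saturates the styrene-type C3=C4 bond much faster than it reduces the chelated aryl aldehyde, and the resulting chroman is inert to the oxidant of step 11.

**Step 3**
Reactants: 4 5,8-dihydroxy-2,2-dimethylchromane-6-carbaldehyde; 5 chloromethyl methyl ether
Product: 6 5-hydroxy-8-(methoxymethoxy)-2,2-dimethylchromane-6-carbaldehyde
Conditions: MOMCl (1.05 equiv), K2CO3, acetone, 0 °C to rt, N2
Reagents that add atoms: chloromethyl methyl ether, COCCl
Why: Williamson-type O-alkylation under mild base takes the free 8-OH and leaves the 5-OH, which is held in a hydrogen bond to the aldehyde; the MOM ether shields this para-alkoxyphenol from oxidation in step 11.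

**Step 4**
Reactants: 6 5-hydroxy-8-(methoxymethoxy)-2,2-dimethylchromane-6-carbaldehyde; 7 benzyl bromide
Product: 8 5-(benzyloxy)-8-(methoxymethoxy)-2,2-dimethylchromane-6-carbaldehyde
Conditions: BnBr, K2CO3, DMF, 60 °C
Reagents that add atoms: benzyl bromide, BrCc1ccccc1
Why: Williamson etherification under forcing conditions alkylates the chelated phenol and installs the acid-stable benzyl ether that keeps this ortho oxygen from attacking the acetal carbon in step 11.

**Step 5**
Reactants: 9 2,4,6-trihydroxyacetophenone; 10 3-chloro-3-methylbut-1-yne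
Product: 11 1-[2,6-dihydroxy-4-(2-methylbut-3-yn-2-yloxy)phenyl]ethanone
Conditions: K2CO3, KI, CuI (cat.), acetone, reflux
Reagents that add atoms: 3-chloro-3-methylbut-1-yne, C#CC(C)(C)Cl
Why: Copper-assisted O-propargylation (Williamson type) takes place at the 4-OH, the most acidic hydroxyl and the only one not next to the acetyl group, which fixes the future pyran oxygen para to the ketone.

**Step 6**
Reactants: 11 1-[2,6-dihydroxy-4-(2-methylbut-3-yn-2-yloxy)phenyl]ethanone
Product: 12 1-(5,7-dihydroxy-2,2-dimethyl-2H-chromen-6-yl)ethanone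
Conditions: N,N-diethylaniline, 190 °C
Reagents that add atoms: none
Why: Aryl propargyl ether Claisen rearrangement, 1,5-hydrogen shift and oxa-6π electrocyclisation build the chromene at one of two equivalent ortho carbons, so only one constitution can arise.

**Step 7**
Reactants: 12 1-(5,7-dihydroxy-2,2-dimethyl-2H-chromen-6-yl)ethanone
Product: 13 1-(5,7-dihydroxy-2,2-dimethylchroman-6-yl)ethanone
Conditions: H2 (1 atm), Pd/C, EtOAc, rt
Reagents that add atoms: none
Why: Catalytic hydrogenation of the chromene double bond leaves the chelated aryl ketone untouched and masks the pyran as a chroman for step 11.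

**Step 8**
Reactants: 13 1-(5,7-dihydroxy-2,2-dimethylchroman-6-yl)ethanone; 7 benzyl bromide
Product: 14 1-[7-(benzyloxy)-5-hydroxy-2,2-dimethylchroman-6-yl]ethanone
Conditions: BnBr (1.0 equiv), K2CO3, acetone, reflux
Reagents that add atoms: benzyl bromide, BrCc1ccccc1
Why: Williamson mono-benzylation should go to the 7-OH, which is less hindered and less firmly chelated than the 5-OH buttressed by the ring CH2, the same preference that leaves the hydroxyl next to the C-alkyl group free in C-alkylphloroacetophenones; the remaining 5-OH is the one that must close ring C.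

**Step 9**
Reactants: 14 1-[7-(benzyloxy)-5-hydroxy-2,2-dimethylchroman-6-yl]ethanone; 15 N-iodosuccinimide
Product: 16 1-[7-(benzyloxy)-5-hydroxy-8-iodo-2,2-dimethylchroman-6-yl]ethanone
Conditions: NIS, DMF, 0 °C to rt
Reagents that add atoms: N-iodosuccinimide, O=C1CCC(=O)N1I
Why: Electrophilic aromatic iodination can only occur at C8, the single unsubstituted ring carbon and para to the free phenol; the iodide marks the later prenyl position and is inert in steps 10 to 14.

**Step 10**
Reactants: 16 1-[7-(benzyloxy)-5-hydroxy-8-iodo-2,2-dimethylchroman-6-yl]ethanone; 8 5-(benzyloxy)-8-(methoxymethoxy)-2,2-dimethylchromane-6-carbaldehyde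
Product: 17 (E)-1-[7-(benzyloxy)-5-hydroxy-8-iodo-2,2-dimethylchroman-6-yl]-3-[5-(benzyloxy)-8-(methoxymethoxy)-2,2-dimethylchroman-6-yl]prop-2-en-1-one
Conditions: KOH (50 % aq.), EtOH, rt
Reagents that add atoms: none
Why: Claisen–Schmidt aldol condensation of the methyl ketone with the non-enolisable aldehyde gives the E-enone by E1cB loss of water.

**Step 11**
Reactants: 17 (E)-1-[7-(benzyloxy)-5-hydroxy-8-iodo-2,2-dimethylchroman-6-yl]-3-[5-(benzyloxy)-8-(methoxymethoxy)-2,2-dimethylchroman-6-yl]prop-2-en-1-one
Product: 19 5,2′-bis(benzyloxy)-5′-hydroxy-6-iodoisoflavone with 2,2-dimethyl-3,4-dihydropyran rings fused at C7(O)–C8 and at C4′(O)–C3′, via dimethyl acetal 18 (not isolated)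
Conditions: Tl(NO3)3·3H2O (1.2 equiv), MeOH/HC(OMe)3, rt; then 10 % aq. HCl, reflux
Reagents that add atoms: none
Why: Trivalent thallium adds as an electrophile to Cα of the enone while methanol attacks Cβ, and heterolysis of the weak C–Tl bond (thallium leaves in its monovalent state) is assisted by the electron-rich ring B through a phenonium ion, so the aryl group moves from Cβ to Cα (new C3–C1′ bond) and methanol traps the oxocarbenium ion at the former Cβ as acetal 18. This is the established thallium trinitrate oxidative rearrangement of 2′-hydroxychalcones to isoflavones, a reaction type that tolerates aryl iodides and benzyl ethers. Acid then ionises the acetal and the chelated phenol closes ring C onto the oxocarbenium carbon (new O1–C2 bond) in a 6-exo-trig mode (6-endo-trig if methanol is lost first to the β-methoxyenone), loss of the second methanol gives the pyranone, and the MOM ether is methanolysed in the same flask. No stereocentre is formed in 19, because the racemic centre of 18 becomes sp2. Aryl migration has to win over direct cyclisation to a flavone or aurone and over attack on other π-bonds; this is secured by the ortho- and para-oxygens of ring B, by methanol trapping before ring closure, and by the absence of any other alkene in 17. The constitution of ring C is secured by the single free ortho hydroxyl on ring A and by the acid-stable benzyl ether on the ring-B ortho oxygen, which cannot compete for the acetal carbon to give a 3-aroylbenzofuran.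

**Step 12**
Reactants: 19 5,2′-bis(benzyloxy)-5′-hydroxy-6-iodoisoflavone bis-chroman; 20 acetic anhydride
Product: 21 5′-acetoxy-5,2′-bis(benzyloxy)-6-iodoisoflavone bis-chroman
Conditions: Ac2O, pyridine, rt
Reagents that add atoms: acetic anhydride, CC(=O)OC(C)=O
Why: Pyridine-promoted O-acylation of the only free hydroxyl masks the 5′-oxygen, which would otherwise form a para-hydroquinone with the 2′-OH and be oxidised to a quinone in step 14.

**Step 13**
Reactants: 21 5′-acetoxy-5,2′-bis(benzyloxy)-6-iodoisoflavone bis-chroman
Product: 22 5′-acetoxy-5,2′-dihydroxy-6-iodoisoflavone bis-chroman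
Conditions: BCl3, C6HMe5, CH2Cl2, −78 °C
Reagents that add atoms: none
Why: Lewis-acid debenzylation with a non-basic cation scavenger (Friedel–Crafts transfer of benzyl to pentamethylbenzene) cleaves both benzyl ethers at low temperature without touching the aryl iodide, the aryl acetate or the chroman ethers, at a stage where no alkene is present.

**Step 14**
Reactants: 22 5′-acetoxy-5,2′-dihydroxy-6-iodoisoflavone bis-chroman
Product: 24 5′-acetoxy-5-hydroxy-6-iodocoumaronochromone (furan O from C2′ to C2) with 2,2-dimethyl-2H-pyran rings fused at C7(O)–C8 and C4′(O)–C3′, via furan-closed bis-chroman 23 (not isolated)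
Conditions: DDQ (4 equiv), 1,4-dioxane, rt then reflux
Reagents that add atoms: none
Why: DDQ dehydrogenation first forms the C2–O bond from the 2′-phenol (the dehydrogenative cyclisation known for 2′-hydroxyisoflavones), and benzylic hydride abstraction at C4 of each oxygen-activated chroman followed by proton loss then gives the two 2,2-dimethylchromenes.

**Step 15**
Reactants: 24 5′-acetoxy-5-hydroxy-6-iodo bis-chromene coumaronochromone; 25 tributyl(3-methylbut-2-en-1-yl)stannane
Product: 27 CNP0323631.0 (5,5′-dihydroxy-6-prenylcoumaronochromone with 2,2-dimethyl-2H-pyran rings fused at C7(O)–C8 and C4′(O)–C3′), via prenylated acetate 26 (not isolated)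
Conditions: Pd(PPh3)4 (10 mol %), DMF, 90 °C; then K2CO3, MeOH, rt
Reagents that add atoms: tributyl(3-methylbut-2-en-1-yl)stannane, CCCC[Sn](CCCC)(CCCC)CC=C(C)C
Why: Stille cross-coupling transfers the prenyl group through its CH2 terminus to the aryl iodide, and base-catalysed methanolysis (transesterification) of the aryl acetate in the same flask frees the 5′-OH without affecting the alkenes.

**Compound list**
1 | 2,4,5-trihydroxybenzaldehyde | O=Cc1cc(O)c(O)cc1O | starting material
2 | 3-methylbut-2-enal | CC(C)=CC=O | starting material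
3 | 5,8-dihydroxy-2,2-dimethyl-2H-chromene-6-carbaldehyde | O=Cc1cc(O)c2c(c1O)C=CC(C)(C)O2 | intermediate
4 | 5,8-dihydroxy-2,2-dimethylchromane-6-carbaldehyde | O=Cc1cc(O)c2c(c1O)CCC(C)(C)O2 | intermediate
5 | chloromethyl methyl ether | COCCl | starting material
6 | 5-hydroxy-8-(methoxymethoxy)-2,2-dimethylchromane-6-carbaldehyde | O=Cc1cc(OCOC)c2c(c1O)CCC(C)(C)O2 | intermediate
7 | benzyl bromide | BrCc1ccccc1 | starting material
8 | 5-(benzyloxy)-8-(methoxymethoxy)-2,2-dimethylchromane-6-carbaldehyde | O=Cc1cc(OCOC)c2c(c1OCc1ccccc1)CCC(C)(C)O2 | intermediate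
9 | 2,4,6-trihydroxyacetophenone | CC(=O)c1c(O)cc(O)cc1O | starting material
10 | 3-chloro-3-methylbut-1-yne | C#CC(C)(C)Cl | starting material
11 | 1-[2,6-dihydroxy-4-(2-methylbut-3-yn-2-yloxy)phenyl]ethanone | CC(=O)c1c(O)cc(OC(C)(C)C#C)cc1O | intermediate
12 | 1-(5,7-dihydroxy-2,2-dimethyl-2H-chromen-6-yl)ethanone | CC(=O)c1c(O)cc2c(c1O)C=CC(C)(C)O2 | intermediate
13 | 1-(5,7-dihydroxy-2,2-dimethylchroman-6-yl)ethanone | CC(=O)c1c(O)cc2c(c1O)CCC(C)(C)O2 | intermediate
14 | 1-[7-(benzyloxy)-5-hydroxy-2,2-dimethylchroman-6-yl]ethanone | CC(=O)c1c(OCc2ccccc2)cc2c(c1O)CCC(C)(C)O2 | intermediate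
15 | N-iodosuccinimide | O=C1CCC(=O)N1I | starting material
16 | 1-[7-(benzyloxy)-5-hydroxy-8-iodo-2,2-dimethylchroman-6-yl]ethanone | CC(=O)c1c(OCc2ccccc2)c(I)c2c(c1O)CCC(C)(C)O2 | intermediate
17 | (E)-1-[7-(benzyloxy)-5-hydroxy-8-iodo-2,2-dimethylchroman-6-yl]-3-[5-(benzyloxy)-8-(methoxymethoxy)-2,2-dimethylchroman-6-yl]prop-2-en-1-one | O=C(/C=C/c1cc(OCOC)c2c(c1OCc1ccccc1)CCC(C)(C)O2)c1c(OCc2ccccc2)c(I)c2c(c1O)CCC(C)(C)O2 | intermediate
18 | 1-[7-(benzyloxy)-5-hydroxy-8-iodo-2,2-dimethylchroman-6-yl]-2-[5-(benzyloxy)-8-(methoxymethoxy)-2,2-dimethylchroman-6-yl]-3,3-dimethoxypropan-1-one (racemic) | COC(OC)C(c1cc(OCOC)c2c(c1OCc1ccccc1)CCC(C)(C)O2)C(=O)c1c(OCc2ccccc2)c(I)c2c(c1O)CCC(C)(C)O2 | intermediate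
19 | 5,2′-bis(benzyloxy)-5′-hydroxy-6-iodoisoflavone with 2,2-dimethyl-3,4-dihydropyran rings fused at C7(O)–C8 and C4′(O)–C3′ | O=c1c(-c2cc(O)c3c(c2OCc2ccccc2)CCC(C)(C)O3)coc2c1c(OCc1ccccc1)c(I)c1c2CCC(C)(C)O1 | intermediate
20 | acetic anhydride | CC(=O)OC(C)=O | starting material
21 | 5′-acetate of 19 | O=c1c(-c2cc(OC(C)=O)c3c(c2OCc2ccccc2)CCC(C)(C)O3)coc2c1c(OCc1ccccc1)c(I)c1c2CCC(C)(C)O1 | intermediate
22 | 5′-acetoxy-5,2′-dihydroxy-6-iodoisoflavone with the same two fused dihydropyran rings | O=c1c(-c2cc(OC(C)=O)c3c(c2O)CCC(C)(C)O3)coc2c1c(O)c(I)c1c2CCC(C)(C)O1 | intermediate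
23 | 5′-acetoxy-5-hydroxy-6-iodocoumaronochromone (furan O from C2′ to C2) with both pyran rings still saturated | Ic1c2c(c3oc4oc5c6c(c(OC(C)=O)cc5c4c(=O)c3c1O)OC(C)(C)CC6)CCC(C)(C)O2 | intermediate
24 | 5′-acetoxy-5-hydroxy-6-iodocoumaronochromone with 2,2-dimethyl-2H-pyran rings fused at C7(O)–C8 and C4′(O)–C3′ | Ic1c2c(c3oc4oc5c6c(c(OC(C)=O)cc5c4c(=O)c3c1O)OC(C)(C)C=C6)C=CC(C)(C)O2 | intermediate
25 | tributyl(3-methylbut-2-en-1-yl)stannane | CCCC[Sn](CCCC)(CCCC)CC=C(C)C | starting material
26 | 5′-acetate of the target (6-prenyl in place of 6-iodo in 24) | CC(C)=CCc1c2c(c3oc4oc5c6c(c(OC(C)=O)cc5c4c(=O)c3c1O)OC(C)(C)C=C6)C=CC(C)(C)O2 | intermediate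
27 | CNP0323631.0 | CC(C)=CCc1c2c(c3oc4oc5c6c(c(O)cc5c4c(=O)c3c1O)OC(C)(C)C=C6)C=CC(C)(C)O2 | target

**Totals**
Total step count: 15.
Longest linear sequence: 11 steps (9 → 11 → 12 → 13 → 14 → 16 → 17 → 19 → 21 → 22 → 24 → 27).

**Steps most likely to fail**

Step 14. Dehydrogenation of the ring-A chroman may stall after the furan has closed, because its arene is conjugated to the carbonyl and carries iodine, and long heating with excess quinone may erode the product. The fallback uncouples the three oxidations. From 22, one equivalent of DDQ at room temperature closes only the furan and the bis-chroman 23 is isolated. Radical benzylic bromination (NBS, AIBN, PhCF3, reflux) at C4 of both chromans gives the bis(4-bromochroman) F3. E2 elimination with DBU in toluene then returns the route at 24.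

Step 15. Transmetalation at the doubly ortho-substituted iodide may be slow, so that protodeiodination or allylic transposition to the 1,1-dimethylallyl isomer competes. The fallback builds the prenyl group in two stages. From 24, Stille coupling with allyltributylstannane (Pd(PPh3)4, DMF), a smaller donor with no regiochemical choice, gives the 6-allyl acetate F4. Cross-metathesis with 2-methylbut-2-ene and the second-generation Grubbs catalyst (H2IMes)(PCy3)Cl2Ru=CHPh in CH2Cl2 at 40 °C turns allyl into prenyl and rejoins the route at 26, which is deacetylated as before to 27.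

Step 11. Oxythallation of the twisted, doubly ortho-substituted enone may be slower than oxidation of the electron-rich ring B, or of its para-alkoxyphenol if the MOM ether is lost early to the nitric acid formed, so that migration is not clean. The fallback reverses the order of ring closure and aryl shift. From 17, NaOAc in refluxing EtOH closes the free phenol onto the enone (oxa-Michael) to the flavanone F1. PhI(OH)OTs in MeCN then effects the known 2,3-aryl shift of flavanones to the MOM-protected isoflavone F2: trivalent iodine attacks the enol at C3, the aryl group follows from C2, and proton loss gives the C2=C3 bond. HCl in MeOH removes the MOM group and rejoins the route at 19.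

**Further compounds**
F1 | step 11 | 5-(benzyloxy)-2-[5-(benzyloxy)-8-(methoxymethoxy)-2,2-dimethylchroman-6-yl]-6-iodoflavanone with a 2,2-dimethyl-3,4-dihydropyran ring fused at C7(O)–C8 (racemic) | O=C1CC(c2cc(OCOC)c3c(c2OCc2ccccc2)CCC(C)(C)O3)Oc2c1c(OCc1ccccc1)c(I)c1c2CCC(C)(C)O1
F2 | step 11 | 5′-O-methoxymethyl ether of 19 | O=c1c(-c2cc(OCOC)c3c(c2OCc2ccccc2)CCC(C)(C)O3)coc2c1c(OCc1ccccc1)c(I)c1c2CCC(C)(C)O1
F3 | step 14 | 23 brominated at the benzylic CH2 (C4) of both dihydropyran rings (mixture of diastereomers) | Ic1c2c(c3oc4oc5c6c(c(OC(C)=O)cc5c4c(=O)c3c1O)OC(C)(C)CC6Br)C(Br)CC(C)(C)O2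
F4 | step 15 | 6-allyl analogue of 24 (allyl in place of iodine) | C=CCc1c2c(c3oc4oc5c6c(c(OC(C)=O)cc5c4c(=O)c3c1O)OC(C)(C)C=C6)C=CC(C)(C)O2
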